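## Retrosynthetic overview
1. Caespitol (8) comes from desilylation of 7. Compound 7 comes from anodic 6‑endo bromoetherification of the acyclic alkenol 6, which forms C11–O and C10–Br and closes the oxane last.
2. Compound 6 comes from reductive SN1′ opening of dihydropyranol 4/5. This temporary ring makes C8 the only allylic CH2 and fixes the face of the SeO2 oxygenation (C8–O).
3. C1–Cl and C2–Br come from an electrochemical, ionisation‑equilibrated bromochlorination of the ring alkene of 2. This is the new step, and it is anchored by C4.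
4. Compound 2 comes from (−)‑α‑bisabolol (1), which supplies C4 and C7, by selenoetherification and selenoxide elimination.
5. Ring order: the cyclohexane is bought, the temporary dihydropyran is made in step 1 and opened in step 5, and the final oxane is closed in step 6.

Assumption: commercial natural (−)‑α‑bisabolol is the (4S,7S) isomer drawn as 1. Locants are bisabolane numbering: C1 = ring C–CH3, C2 = ring CH, C4 = ring CH bearing the side chain, C7 = carbinol carbon, C8–C11 = chain.

## Route

**Step 1**
Reactants: 1, (−)‑α‑bisabolol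
Product: 2, (2S)‑2,6,6‑trimethyl‑2‑[(1S)‑4‑methylcyclohex‑3‑en‑1‑yl]‑3,6‑dihydro‑2H‑pyran (C9=C10 alkene)
Conditions: PhSeCl (1.05 eq), CH2Cl2, −78→25 °C; then pyridine, 30 % H2O2, 0→25 °C
Reagents that add atoms: none (net loss of H2)
Why: Phenylselenoetherification is reversible, so at 25 °C the Markovnikov 6‑endo selenide (O7 on tertiary C11, PhSe on C10) accumulates at the only alkene that has an internal nucleophile, and selenoxide syn‑elimination can only use a C9–H, with no stereocentre made or touched.

**Step 2**
Reactants: 2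
Product: 3, (2S)‑2‑[(1S,3S,4S)‑3‑bromo‑4‑chloro‑4‑methylcyclohexyl]‑2,6,6‑trimethyl‑3,6‑dihydro‑2H‑pyran (Br and Cl trans‑diequatorial, Br cis to the C4 substituent)
Conditions: Et4NBr (1.05 eq), 2,6‑lutidine·HCl (2.5 eq), HFIP/CH2Cl2 1:1, C(+)|Pt(−), undivided, 2.1 F/mol, 0 °C; then 45 °C, 12–24 h
Reagents that add atoms: tetraethylammonium bromide, CC[N+](CC)(CC)CC.[Br-]; 2,6‑lutidinium chloride, Cc1cccc(C)[nH+]1.[Cl-]
Why: Proposed new method: anodically generated BrCl adds anti to the trisubstituted ring alkene (C9=C10 is 1,2‑disubstituted, next to a quaternary carbon and inductively deactivated) to give first the two trans‑diaxial Fürst–Plattner adducts, whose antiperiplanar C–X bonds re‑ionise with anchimeric assistance in HFIP and swap faces through alkene + BrCl, whereas a diequatorial adduct cannot re‑ionise because the bought C4 centre locks the chair, so material should drain into the diequatorial product of chloride attack at the tertiary carbon of the bromonium cis to C4 (1S,2S); the closest known reaction types are the thermal diaxial→diequatorial 1,2‑interchange of vicinal dihalides and electrochemical or reversible vicinal dihalogenation.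

**Step 3**
Reactants: 3
Product: 4, (2R,3R)‑2‑[(1S,3S,4S)‑3‑bromo‑4‑chloro‑4‑methylcyclohexyl]‑2,6,6‑trimethyl‑3,6‑dihydro‑2H‑pyran‑3‑ol (C8–OH trans to C7‑CH3)
Conditions: SeO2 (0.5 eq), t‑BuOOH (3 eq), CH2Cl2, 25–40 °C
Reagents that add atoms: selenium dioxide, O=[Se]=O (O donor); tert‑butyl hydroperoxide, CC(C)(C)OO (re‑oxidant and ultimate O source)
Why: In this Riley allylic hydroxylation (ene, then [2,3]‑shift) C8H2 is the only allylic C–H, and in the half‑chair that keeps the cyclohexyl group pseudo‑equatorial its pseudo‑axial H lies on the face opposite the two pseudo‑axial methyls (C7‑Me and one C11‑Me), so Se and then O arrive suprafacially on that face to give (8R).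

**Step 4**
Reactants: 4
Product: 5, the 3‑O‑TBS ether of 4
Conditions: TBSOTf, 2,6‑lutidine, CH2Cl2, 0 °C
Reagents that add atoms: tert‑butyldimethylsilyl triflate, CC(C)(C)[Si](C)(C)OS(=O)(=O)C(F)(F)F
Why: Standard silylation gives a non‑participating group for step 5 and blocks O8, which would otherwise close a five‑membered bromoether in step 6.

**Step 5**
Reactants: 5
Product: 6, (2R,3R)‑2‑[(1S,3S,4S)‑3‑bromo‑4‑chloro‑4‑methylcyclohexyl]‑3‑(tert‑butyldimethylsilyloxy)‑6‑methylhept‑5‑en‑2‑ol
Conditions: Et3SiH (5 eq), BF3·OEt2 (1.2 eq), CH2Cl2, −78 °C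
Reagents that add atoms: none (hydrogen only)
Why: In this ionic hydrogenation (SN1′) the Lewis acid ionises the tertiary allylic C11–O bond and the silane delivers hydride irreversibly to the less substituted terminus (C9) of the dimethylallyl cation, restoring the C10=C11 alkene and free O7–H while C7, C8 and the diequatorial β‑bromo tertiary chloride stay untouched.

**Step 6**
Reactants: 6
Product: 7, 8‑O‑TBS‑caespitol, (2R,3R,5R)‑5‑bromo‑2‑[(1S,3S,4S)‑3‑bromo‑4‑chloro‑4‑methylcyclohexyl]‑3‑(TBS‑oxy)‑2,6,6‑trimethyloxane
Conditions: Et4NBr (1.2 eq), HFIP/CH2Cl2 1:1, C(+)|Pt(−), undivided, 2.2 F/mol, 0 °C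
Reagents that add atoms: tetraethylammonium bromide, CC[N+](CC)(CC)CC.[Br-]
Why: Anodic bromide oxidation supplies Br+ for a bromoetherification in which O7–H opens the bromonium at tertiary C11 (6‑endo, Markovnikov, favoured in HFIP) through the chair that has the cyclohexyl group and the developing C10–Br equatorial, which sets (10R) from C7.

**Step 7**
Reactants: 7
Product: 8, caespitol
Conditions: HF·pyridine, THF, 0→25 °C
Reagents that add atoms: none
Why: Non‑basic fluoride cleavage of the Si–O bond leaves the three alkyl halides and the hindered ether untouched.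

## Compound list
1 | (−)‑α‑bisabolol, (2S)‑6‑methyl‑2‑[(1S)‑4‑methylcyclohex‑3‑en‑1‑yl]hept‑5‑en‑2‑ol | O[C@](C)([C@H]1CCC(C)=CC1)CCC=C(C)C | starting material
2 | (2S)‑2,6,6‑trimethyl‑2‑[(1S)‑4‑methylcyclohex‑3‑enyl]‑3,6‑dihydro‑2H‑pyran | CC1(C)O[C@](C)([C@H]2CCC(C)=CC2)CC=C1 | intermediate
3 | ring bromochloride of 2 (1S,3S,4S cyclohexyl) | CC1(C)O[C@](C)([C@H]2CC[C@](C)(Cl)[C@@H](Br)C2)CC=C1 | intermediate
4 | (2R,3R)‑dihydropyran‑3‑ol | CC1(C)O[C@](C)([C@H]2CC[C@](C)(Cl)[C@@H](Br)C2)[C@H](O)C=C1 | intermediate
5 | TBS ether of 4 | CC1(C)O[C@](C)([C@H]2CC[C@](C)(Cl)[C@@H](Br)C2)[C@H](O[Si](C)(C)C(C)(C)C)C=C1 | intermediate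
6 | ring‑opened (2R,3R)‑3‑silyloxy‑hept‑5‑en‑2‑ol | O[C@](C)([C@H]1CC[C@](C)(Cl)[C@@H](Br)C1)[C@H](O[Si](C)(C)C(C)(C)C)CC=C(C)C | intermediate
7 | 8‑O‑TBS‑caespitol | CC1(C)O[C@](C)([C@H]2CC[C@](C)(Cl)[C@@H](Br)C2)[C@H](O[Si](C)(C)C(C)(C)C)C[C@H]1Br | intermediate
8 | caespitol | CC1(C)O[C@](C)([C@H]2CC[C@](C)(Cl)[C@@H](Br)C2)[C@H](O)C[C@H]1Br | target

## Totals and risks
Total steps: 7. Longest linear sequence: 7.

Steps most likely to fail:
1. **Step 2 (new method).** The funnel may stall at the diaxial adducts or scramble the halogens.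
   Fallback (known chemistry):
   - Add BrCl kinetically (NBS/Et4NCl, CH2Cl2, −78 °C).
   - Isolate the trans‑diaxial 1‑bromo‑2‑chloro adduct, which arises from the bromonium cis to C4 being opened at C2.
   - Convert it to 3 by the thermal diaxial→diequatorial 1,2‑interchange (PhCl, about 130–150 °C).
   - Return the other diaxial adduct to 2 with Zn/EtOH.
   This adds one step.
2. **Step 5.** Hydride may attack C11 and give the C9=C10 isopropyl isomer.
   Fallback: leave the cation manifold altogether.
   - Treat free alcohol 4 with BH3·SMe2 so that the O8‑borinate delivers boron to C10 and hydrogen to C9.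
   - The β‑alkoxyborane then eliminates, opening the ring to the C10=C11 alkene.
   - Silylate O8 selectively afterwards.
3. **Step 6.** 5‑exo closure may compete with 6‑endo closure.
   Fallback:
   - Run an equilibrating oxymercuration (Hg(OCOCF3)2, then KBr) to give the 6‑endo oxane with equatorial C10–HgBr.
   - Follow with brominolysis in Br2/pyridine, which proceeds with retention and gives the same equatorial C10–Br.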